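Atom labels: the locants of the target, a bicyclo[3.2.1]octan-2-one (C1 methoxy bridgehead, C2 carbonyl, C3 CH(OMe), C4 CH2, C5 allyl bridgehead, C6 CH-methyl, C7 CH-aryl, C8 CH(OH) bridge), are kept for the same atoms in every intermediate.
Enabling feature: ring C1–C2–C3–C4–C5–C8 has methoxy groups on C1 and C3 on either side of the C2 carbonyl and the quaternary C5 across from it. Without the C1–C7 bond and the C8 oxygen it is a mirror-symmetric 4,4-disubstituted 2,6-dimethoxycyclohexa-2,5-dienone, a dearomatised syringol with a non-stereogenic C5, and C7 is a p-methoxybenzylic carbon that can hold an oxygen, hand it to C8 and then ionise.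
Cuts, backwards: aryl O–Si; C4–H and C3–H (enone); the C8 configuration (aldol across C1–C8); C1–C7, traded for a C7–O–C8 ether; then in one operation O–C8 and C5–allyl, leaving a flat 4-alkylsyringol and allyl methyl carbonate; C7–aryl (aryl metal plus aldehyde); C6–CHO (hydroformylation of a vinylsyringol).
Ring order, forwards: the syringol ring becomes ring C1–C2–C3–C4–C5–C8 on para-allylative dearomatisation, the tetrahydrofuran O–C8–C5–C6–C7 closes in the same flask, and the cyclopentane C1–C7–C6–C5–C8 closes as that ether ring opens (benzyl shift from oxygen to C1).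
Stereochemistry: C6 from ligand-controlled hydroformylation; the C7 carbinol (Felkin–Anh addition) is a sacrificial centre that picks one of two enone arms and so fixes C5; C8 is first tied cis to the tether, then turned by aldol equilibration; C1 follows from the bridge, C7 is re-set from the cation trans to the C6 methyl, and C3 comes from protonation on the face away from the endo aryl group.

Key step: step 6

Remark: 4-vinylsyringol is taken as purchasable, the hand of the hydroformylation ligand is fixed by a test run so that the S aldehyde results, and the C1 epimer drawn for 13 is the one assumed to prevail (either serves, since C1 is planarised in step 7).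

Step 1
Reactants: 1 5-bromo-2-methoxyphenol
Product: 2 (5-bromo-2-methoxyphenoxy)triisopropylsilane
Conditions: TIPSCl, imidazole, DMF, rt
Reagents that add atoms: chlorotriisopropylsilane, CC(C)[Si](Cl)(C(C)C)C(C)C
Why: Imidazole-promoted silylation of a phenol; the bulky silyl ether should stand up to the aryl-metal, hydrogenolysis, palladium, Lewis-acid and alkoxide steps and, being meta to bromine, cannot migrate to carbon after metalation.

Step 2
Reactants: 3 2,6-dimethoxy-4-vinylphenol (4-vinylsyringol)
Product: 4 2-(benzyloxy)-1,3-dimethoxy-5-vinylbenzene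
Conditions: BnBr, K2CO3, acetone, rt (trace BHT)
Reagents that add atoms: benzyl bromide, BrCc1ccccc1
Why: Williamson etherification of the phenol; benzyl masks the acidic hydroxyl through hydroformylation and aryl-metal addition and can later be removed without acid or base.

Step 3
Reactants: 4 2-(benzyloxy)-1,3-dimethoxy-5-vinylbenzene; 5 carbon monoxide
Product: 6 (S)-2-[4-(benzyloxy)-3,5-dimethoxyphenyl]propanal
Conditions: Rh(acac)(CO)2 (0.5 mol %), Ph-BPE [1,2-bis(2,5-diphenylphospholan-1-yl)ethane, antipode that gives the S aldehyde] (0.6 mol %), CO/H2 1:1 (10 bar), toluene, 60 °C; used at once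
Reagents that add atoms: carbon monoxide (compound 5), [C-]#[O+]
Why: Rhodium-catalysed asymmetric hydroformylation of a styrene is branched-selective (benzylic rhodium alkyl) and sets C6 by the chiral bisphosphine; the α-aryl aldehyde is carried on cold and without delay because this centre epimerises easily.

Step 4
Reactants: 2 (5-bromo-2-methoxyphenoxy)triisopropylsilane; 6 (S)-2-[4-(benzyloxy)-3,5-dimethoxyphenyl]propanal
Product: 9 (1R,2S)-2-[4-(benzyloxy)-3,5-dimethoxyphenyl]-1-[4-methoxy-3-(triisopropylsilyloxy)phenyl]propan-1-ol, via aryllithium 7 (not isolated), via aryltitanium triisopropoxide 8 (not isolated)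
Conditions: 2, n-BuLi, THF, −78 °C; ClTi(OiPr)3, −78 to −40 °C; then 6, −78 to −20 °C; aq. NH4Cl
Reagents that add atoms: none
Why: Bromine–lithium exchange and transmetalation give a non-basic aryltitanium that adds 1,2 to the aldehyde without enolising it, and Felkin–Anh control by the neighbouring aryl/methyl centre should favour the (1R,2S) carbinol; the minor diastereomer is removed here by chromatography.

Step 5
Reactants: 9 (1R,2S)-2-[4-(benzyloxy)-3,5-dimethoxyphenyl]-1-[4-methoxy-3-(triisopropylsilyloxy)phenyl]propan-1-ol
Product: 10 4-{(1R,2S)-1-hydroxy-1-[4-methoxy-3-(triisopropylsilyloxy)phenyl]propan-2-yl}-2,6-dimethoxyphenol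
Conditions: H2 (1 atm), 10% Pd/C, EtOAc, rt
Reagents that add atoms: none
Why: Hydrogenolysis of an aryl benzyl ether on Pd/C under neutral conditions is much faster than loss of the secondary benzylic hydroxyl and leaves the silyl ether alone; it is placed before any alkene enters the molecule.

Step 6
Reactants: 10 4-{(1R,2S)-1-hydroxy-1-[4-methoxy-3-(triisopropylsilyloxy)phenyl]propan-2-yl}-2,6-dimethoxyphenol; 11 allyl methyl carbonate
Product: 13 (2R,3S,3aR,7S,7aR)-3a-allyl-5,7-dimethoxy-2-[4-methoxy-3-(triisopropylsilyloxy)phenyl]-3-methyl-3,3a,7,7a-tetrahydro-1-benzofuran-6(2H)-one, via symmetric cyclohexadienone 12 (not isolated)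
Conditions: 11 (1.0 equiv), Pd2(dba)3·CHCl3 (2.5 mol %), PPh3 (10 mol %), Cs2CO3 (0.2 equiv), THF, 25 to 60 °C
Reagents that add atoms: allyl methyl carbonate (compound 11), C=CCOC(=O)OC
Why: Proposed new method: zerovalent palladium ionises carbonate 11, the methoxide set free (with loss of CO2) deprotonates the phenol, and the ambident phenoxide meets the allylpalladium cation; O-allylation and attack at the methoxy-bearing ortho carbons can be undone (re-ionisation, retro-Claisen) or passed on by a Cope shift, whereas attack of the para carbon C5 gives dienone 12, the only isomer with an exit, namely conjugate addition of the C7 hydroxyl to C8. The closest known reaction types are the palladium-catalysed allylic dearomatisation of para-substituted phenols (intramolecular) and of naphthols (intermolecular), the para-Claisen course of 2,6-disubstituted aryl allyl ethers, and the oxa-Michael desymmetrisation of 4,4-disubstituted cyclohexadienones. One ring closes, the tetrahydrofuran O–C8–C5–C6–C7, by 5-exo-trig oxa-Michael addition, and the three-atom tether allows only a cis ring fusion, which sets C8. C5 becomes stereogenic through the choice between the two diastereotopic enone arms, decided by the (1R,2S) side chain because the 2,3-cis tetrahydrofuran can carry aryl and methyl on the convex face (methyl cis to allyl) for one arm only, and the base-reversible addition lets this isomer gather; C1 is set on protonation and is planarised again in step 7. The step needs para-C-allylation over O- and ortho-allylation, which rests on the reversibility of the latter under zerovalent palladium together with the drain open only to the para adduct, and it needs one enone arm of two, which the substrate's own stereocentres supply. One equivalent of 11 is used so that the α-methoxy ketone of 13 is not allylated in turn.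

Step 7
Reactants: 13 (2R,3S,3aR,7S,7aR)-3a-allyl-5,7-dimethoxy-2-[4-methoxy-3-(triisopropylsilyloxy)phenyl]-3-methyl-3,3a,7,7a-tetrahydro-1-benzofuran-6(2H)-one
Product: 14 (2R,3S,3aR,7aR)-3a-allyl-5,7-dimethoxy-2-[4-methoxy-3-(triisopropylsilyloxy)phenyl]-3-methyl-6-(trimethylsilyloxy)-2,3,3a,7a-tetrahydro-1-benzofuran
Conditions: TMSOTf, Et3N, CH2Cl2, 0 °C; pentane extraction, no aqueous work-up
Reagents that add atoms: trimethylsilyl triflate, C[Si](C)(C)OS(=O)(=O)C(F)(F)F
Why: Soft enolisation (silyl triflate and amine) can only run toward C1, the single α-carbon that bears hydrogen, and turns the ketone into a silyl enol ether whose C1 is nucleophilic.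

Step 8
Reactants: 14 (2R,3S,3aR,7aR)-3a-allyl-5,7-dimethoxy-2-[4-methoxy-3-(triisopropylsilyloxy)phenyl]-3-methyl-6-(trimethylsilyloxy)-2,3,3a,7a-tetrahydro-1-benzofuran
Product: 16 (1S,5R,6R,7S,8R)-5-allyl-8-hydroxy-1,3-dimethoxy-7-[4-methoxy-3-(triisopropylsilyloxy)phenyl]-6-methylbicyclo[3.2.1]oct-3-en-2-one, via trimethylsilyl ether 15 (not isolated)
Conditions: TMSOTf (0.2 equiv), CH2Cl2, −78 °C; then 1 M HCl, THF, 0 °C
Reagents that add atoms: none
Why: Silylation of the ring oxygen and ionisation of the p-methoxybenzylic C7–O bond give a cation that C1 of the silyl enol ether captures (intramolecular Mukaiyama-type SN1 alkylation, the known acid-induced change of hydrobenzofuranoid into bicyclo[3.2.1]octanoid neolignans), which closes the cyclopentane C1–C7–C6–C5–C8, passes the silyl group to the C8 oxygen, fixes C1 through the bridge and should re-set C7 with the aryl group endo, trans to the C6 methyl; the competing cleavage of the C8–O bond only returns the dienone ether, which can re-close through the same oxonium ion.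

Step 9
Reactants: 16 (1S,5R,6R,7S,8R)-5-allyl-8-hydroxy-1,3-dimethoxy-7-[4-methoxy-3-(triisopropylsilyloxy)phenyl]-6-methylbicyclo[3.2.1]oct-3-en-2-one
Product: 17 (1S,5R,6R,7S,8S)-5-allyl-8-hydroxy-1,3-dimethoxy-7-[4-methoxy-3-(triisopropylsilyloxy)phenyl]-6-methylbicyclo[3.2.1]oct-3-en-2-one
Conditions: t-BuOK (0.2 equiv), THF, 0 °C to rt; AcOH
Reagents that add atoms: none
Why: Retro-aldol/aldol equilibration of the β-hydroxy ketone across C1–C8 (the enolate can only re-close on the same face of C1, so C8 alone changes, and C3 is still sp2) should settle on the 8S epimer, whose hydroxyl lies over the flat enone bridge instead of against the exo C6 methyl.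

Step 10
Reactants: 17 (1S,5R,6R,7S,8S)-5-allyl-8-hydroxy-1,3-dimethoxy-7-[4-methoxy-3-(triisopropylsilyloxy)phenyl]-6-methylbicyclo[3.2.1]oct-3-en-2-one
Product: 18 (1S,3S,5S,6R,7S,8S)-5-allyl-8-hydroxy-1,3-dimethoxy-7-[4-methoxy-3-(triisopropylsilyloxy)phenyl]-6-methylbicyclo[3.2.1]octan-2-one
Conditions: [(Ph3P)CuH]6 (0.4 equiv), H2O (3 equiv), degassed THF/toluene, rt
Reagents that add atoms: none
Why: Conjugate reduction by the phosphine copper hydride touches the enone but not the isolated terminal alkene, and water protonates the copper enolate at C3 from the C8 side, the other face being covered by the endo aryl group, under conditions that stay neutral for the aldol unit.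

Step 11
Reactants: 18 (1S,3S,5S,6R,7S,8S)-5-allyl-8-hydroxy-1,3-dimethoxy-7-[4-methoxy-3-(triisopropylsilyloxy)phenyl]-6-methylbicyclo[3.2.1]octan-2-one
Product: 19 (1S,3S,5S,6R,7S,8S)-5-allyl-8-hydroxy-7-(3-hydroxy-4-methoxyphenyl)-1,3-dimethoxy-6-methylbicyclo[3.2.1]octan-2-one (CNP0209708.1)
Conditions: TBAF, AcOH (1:1.2), THF, 0 °C
Reagents that add atoms: none
Why: Fluoride cleavage of the aryl silyl ether, buffered with acetic acid so that neither the phenoxide nor the aldol unit nor the epimerisable C3 meets base.

Compound list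
1 | 5-bromo-2-methoxyphenol | COc1ccc(Br)cc1O | starting material
2 | (5-bromo-2-methoxyphenoxy)triisopropylsilane | COc1ccc(Br)cc1O[Si](C(C)C)(C(C)C)C(C)C | intermediate
3 | 2,6-dimethoxy-4-vinylphenol | C=Cc1cc(OC)c(O)c(OC)c1 | starting material
4 | 2-(benzyloxy)-1,3-dimethoxy-5-vinylbenzene | C=Cc1cc(OC)c(OCc2ccccc2)c(OC)c1 | intermediate
5 | carbon monoxide | [C-]#[O+] | starting material
6 | (S)-2-[4-(benzyloxy)-3,5-dimethoxyphenyl]propanal | O=C[C@@H](C)c1cc(OC)c(OCc2ccccc2)c(OC)c1 | intermediate
7 | [4-methoxy-3-(triisopropylsilyloxy)phenyl]lithium | COc1ccc([Li])cc1O[Si](C(C)C)(C(C)C)C(C)C | intermediate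
8 | [4-methoxy-3-(triisopropylsilyloxy)phenyl]titanium triisopropoxide | COc1ccc(cc1O[Si](C(C)C)(C(C)C)C(C)C)[Ti](OC(C)C)(OC(C)C)OC(C)C | intermediate
9 | (1R,2S)-2-[4-(benzyloxy)-3,5-dimethoxyphenyl]-1-[4-methoxy-3-(triisopropylsilyloxy)phenyl]propan-1-ol | COc1cc(cc(OC)c1OCc2ccccc2)[C@H](C)[C@@H](O)c3ccc(OC)c(O[Si](C(C)C)(C(C)C)C(C)C)c3 | intermediate
10 | 4-{(1R,2S)-1-hydroxy-1-[4-methoxy-3-(triisopropylsilyloxy)phenyl]propan-2-yl}-2,6-dimethoxyphenol | COc1cc(cc(OC)c1O)[C@H](C)[C@@H](O)c3ccc(OC)c(O[Si](C(C)C)(C(C)C)C(C)C)c3 | intermediate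
11 | allyl methyl carbonate | C=CCOC(=O)OC | starting material
12 | 4-allyl-4-{(1R,2S)-1-hydroxy-1-[4-methoxy-3-(triisopropylsilyloxy)phenyl]propan-2-yl}-2,6-dimethoxycyclohexa-2,5-dien-1-one | C=CCC1([C@H](C)[C@@H](O)c2ccc(OC)c(O[Si](C(C)C)(C(C)C)C(C)C)c2)C=C(OC)C(=O)C(OC)=C1 | intermediate
13 | (2R,3S,3aR,7S,7aR)-3a-allyl-5,7-dimethoxy-2-[4-methoxy-3-(triisopropylsilyloxy)phenyl]-3-methyl-3,3a,7,7a-tetrahydro-1-benzofuran-6(2H)-one | C=CC[C@@]12C=C(OC)C(=O)[C@@H](OC)[C@@H]1O[C@@H](c3ccc(OC)c(O[Si](C(C)C)(C(C)C)C(C)C)c3)[C@H]2C | intermediate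
14 | (2R,3S,3aR,7aR)-3a-allyl-5,7-dimethoxy-2-[4-methoxy-3-(triisopropylsilyloxy)phenyl]-3-methyl-6-(trimethylsilyloxy)-2,3,3a,7a-tetrahydro-1-benzofuran | C=CC[C@@]12C=C(OC)C(O[Si](C)(C)C)=C(OC)[C@@H]1O[C@@H](c3ccc(OC)c(O[Si](C(C)C)(C(C)C)C(C)C)c3)[C@H]2C | intermediate
15 | (1S,5R,6R,7S,8R)-5-allyl-1,3-dimethoxy-7-[4-methoxy-3-(triisopropylsilyloxy)phenyl]-6-methyl-8-(trimethylsilyloxy)bicyclo[3.2.1]oct-3-en-2-one | C=CC[C@]12C=C(OC)C(=O)[C@](OC)([C@H](c3ccc(OC)c(O[Si](C(C)C)(C(C)C)C(C)C)c3)[C@H]1C)[C@@H]2O[Si](C)(C)C | intermediate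
16 | (1S,5R,6R,7S,8R)-5-allyl-8-hydroxy-1,3-dimethoxy-7-[4-methoxy-3-(triisopropylsilyloxy)phenyl]-6-methylbicyclo[3.2.1]oct-3-en-2-one | C=CC[C@]12C=C(OC)C(=O)[C@](OC)([C@H](c3ccc(OC)c(O[Si](C(C)C)(C(C)C)C(C)C)c3)[C@H]1C)[C@@H]2O | intermediate
17 | (1S,5R,6R,7S,8S)-5-allyl-8-hydroxy-1,3-dimethoxy-7-[4-methoxy-3-(triisopropylsilyloxy)phenyl]-6-methylbicyclo[3.2.1]oct-3-en-2-one | C=CC[C@]12C=C(OC)C(=O)[C@](OC)([C@H](c3ccc(OC)c(O[Si](C(C)C)(C(C)C)C(C)C)c3)[C@H]1C)[C@H]2O | intermediate
18 | (1S,3S,5S,6R,7S,8S)-5-allyl-8-hydroxy-1,3-dimethoxy-7-[4-methoxy-3-(triisopropylsilyloxy)phenyl]-6-methylbicyclo[3.2.1]octan-2-one | C=CC[C@]12C[C@H](OC)C(=O)[C@](OC)([C@H](c3ccc(OC)c(O[Si](C(C)C)(C(C)C)C(C)C)c3)[C@H]1C)[C@H]2O | intermediate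
19 | (1S,3S,5S,6R,7S,8S)-5-allyl-8-hydroxy-7-(3-hydroxy-4-methoxyphenyl)-1,3-dimethoxy-6-methylbicyclo[3.2.1]octan-2-one | C=CC[C@]12C[C@H](OC)C(=O)[C@](OC)([C@H](c3ccc(OC)c(O)c3)[C@H]1C)[C@H]2O | target

Total step count: 11. Longest linear sequence: 10 steps (steps 2 to 11, from 4-vinylsyringol 3).

Steps most likely to fail

Step 6 (the new method). The allyl group may stay on the phenol oxygen, or the dearomatised para adduct may not be drained fast enough by the oxa-Michael closure to outweigh the lost aromaticity. The palladium could also spend the carbonate on the α-methoxy ketone of the product. The fallback leaves the metal out and uses the thermal sigmatropic route. Phenol 10 is O-allylated (allyl bromide, K2CO3, acetone) to the allyl aryl ether F1. F1 is then heated (N,N-diethylaniline, about 180 °C, sealed tube), so that the aromatic Claisen rearrangement to the ortho dienone and the Cope shift to the para dienone 12 run in sequence. This is the classical para-Claisen course of 2,6-disubstituted aryl allyl ethers, and the amine solvent promotes the same oxa-Michael closure. The sequence sets out from 10 and comes back to the route at 13.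

Step 8. The Lewis acid may reopen the ether at C8 (retro-oxa-Michael through the silyloxy-pentadienyl cation) faster than it ionises C7, or the benzylic cation may lose a proton to a styrene before C1 reaches it. A third possibility is capture on the wrong face of C7. The fallback drops the silyl enol ether and rearranges ketone 13 itself under protic, equilibrating conditions (catalytic TfOH in hexafluoroisopropanol/CH2Cl2, 0 °C). There ether opening, styrene formation and benzylic ionisation are all reversible, and the C–C bonded β-hydroxy ketone is the expected resting point. This is the acid-induced hydrobenzofuranoid-to-bicyclooctanoid isomerisation in its classical form. It sets out from 13 and comes back at 16 without any new isolated compound.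

Step 9. The retro-aldol opening may not be followed by clean re-closure, so that material is lost through the ring-opened keto aldehyde, or the equilibration may stop short. The fallback changes C8 by hydrogen transfer instead of C–C cleavage. Alcohol 16 is oxidised with Dess–Martin periodinane to the 2,8-dione F2. F2 is then reduced under reversible Meerwein–Ponndorf–Verley conditions (Al(OiPr)3, i-PrOH, toluene, 50 to 80 °C), which lead to the more stable carbinol. Irreversible hydride reagents are avoided because attack over the open enone bridge would return 16. The sequence sets out from 16 and comes back at 17.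

Further compounds
F1 | step 6 | (1R,2S)-2-[4-(allyloxy)-3,5-dimethoxyphenyl]-1-[4-methoxy-3-(triisopropylsilyloxy)phenyl]propan-1-ol | C=CCOc1c(OC)cc(cc1OC)[C@H](C)[C@@H](O)c2ccc(OC)c(O[Si](C(C)C)(C(C)C)C(C)C)c2
F0 | step 8 | none | none
F2 | step 9 | (1S,5R,6R,7S)-5-allyl-1,3-dimethoxy-7-[4-methoxy-3-(triisopropylsilyloxy)phenyl]-6-methylbicyclo[3.2.1]oct-3-ene-2,8-dione | C=CC[C@]12C=C(OC)C(=O)[C@](OC)([C@H](c3ccc(OC)c(O[Si](C(C)C)(C(C)C)C(C)C)c3)[C@H]1C)C2=O
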